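**Assumptions:** The target SMILES decodes to the (1S,2S)-cyclohexanol with the side chain trans to OH (cis to the carbinol methyl) and three E olefins. Isomerically pure (5E)-geranylacetone is purchased, and a recombinant squalene–hopene cyclase (SHC) is used as the catalyst. Reagents are named with SMILES in each step and are not numbered.

## Retrosynthetic overview

1. Final bond C9–C10: B-alkyl Suzuki–Miyaura union of ring-bearing (E)-vinyl iodide **6** with the 9-BBN borane of geraniol-derived trienol **11**, with both OH groups free.
2. E-C10=C11(Me): Zr-catalysed methylalumination/iodination of a terminal alkyne, itself made from a methyl ketone.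
3. Key step, and the only ring: SHC-catalysed enantioselective protonative cyclisation of (E)-geranylacetone terminated by its own ketone oxygen. This sets both stereocentres in step 1; the transient dihydropyran ring is then hydrolysed.
4. Deliberately avoided: coupling a resolved or chiral-pool cyclohexanol sulfone/halide to a farnesyl chain.

## Route

**Step 1**
Reactants: **1**, (5E)-6,10-dimethylundeca-5,9-dien-2-one ((E)-geranylacetone)
Product: **2**, (4aS,8aS)-2,5,5,8a-tetramethyl-4a,5,6,7,8,8a-hexahydro-4H-chromene (trans-fused bicyclic enol ether)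
Conditions: recombinant A. acidocaldarius SHC (active-site variant, E. coli whole cells), citrate buffer pH 6.0, 0.2% Triton X-100, 30 °C
Reagents that add atoms: none
Why: Class-II terpene-cyclase Brønsted-acid catalysis of a substrate class SHCs are known to accept: the terminal olefin is protonated in the enzyme's chair fold, the ring closes, and the ketone oxygen captures the tertiary cation anti across the E-olefin (then H+ loss), so anti addition fixes the trans C–C/C–O relationship and the enzyme's facial bias (the same sense as in hopene/ambroxide formation) gives 4aS,8aS.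

**Step 2**
Reactants: **2**
Product: **3**, 4-[(1S,2S)-2-hydroxy-2,6,6-trimethylcyclohexyl]butan-2-one
Conditions: oxalic acid (cat.), THF/H2O, 0 °C to rt
Reagents that add atoms: water, O
Why: Enol ether hydrolysis breaks only the vinylic C2–O bond, so the tertiary C–O stereocentre is retained and both stereocentres of the target are now in place.

**Step 3**
Reactants: **3**
Product: **4**, 4-[(1S,2S)-2,6,6-trimethyl-2-(trimethylsilyloxy)cyclohexyl]butan-2-one
Conditions: N-(trimethylsilyl)imidazole, CH2Cl2, rt
Reagents that add atoms: N-(trimethylsilyl)imidazole, C[Si](C)(C)n1ccnc1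
Why: Silylation of the hindered tertiary alcohol without enolising the ketone, so the oxygen cannot be phosphorylated or form a hemiketal alkoxide in step 4.

**Step 4**
Reactants: **4**
Product: **5**, {[(1S,2S)-2-(but-3-yn-1-yl)-1,3,3-trimethylcyclohexyl]oxy}trimethylsilane
Conditions: LDA, THF, −78 °C; ClP(O)(OEt)2, −78 °C to rt; then LDA (2.3 equiv), −78 °C to rt
Reagents that add atoms: none
Why: Negishi methyl ketone to terminal alkyne conversion: the kinetic methyl-side enolate is O-phosphorylated and LDA eliminates the enol phosphate, with acetylide formation preventing allene isomerisation.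

**Step 5**
Reactants: **5**
Product: **6**, (1S,2S)-2-[(3E)-4-iodo-3-methylbut-3-en-1-yl]-1,3,3-trimethylcyclohexan-1-ol
Conditions: Me3Al (3 equiv), Cp2ZrCl2 (0.2 equiv), H2O (1.5 equiv), CH2Cl2, −30 to 0 °C; I2, THF, −30 to 0 °C; work-up 1 M HCl/THF, rt
Reagents that add atoms: trimethylaluminium, C[Al](C)C; iodine, II
Why: Negishi Zr-catalysed carboalumination adds Me and Al syn across the alkyne with Al on the terminal carbon, and iodinolysis with retention gives the E-trisubstituted vinyl iodide; the acidic work-up removes the TMS ether.

**Step 6**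
Reactants: **7**, (2E)-3,7-dimethylocta-2,6-dien-1-yl acetate (geranyl acetate)
Product: **8**, (2E,6E)-8-hydroxy-3,7-dimethylocta-2,6-dien-1-yl acetate
Conditions: SeO2 (0.3 equiv), t-BuOOH, salicylic acid (cat.), CH2Cl2, rt
Reagents that add atoms: selenium dioxide, O=[Se]=O (oxygen donor); tert-butyl hydroperoxide, CC(C)(C)OO (terminal oxidant)
Why: Sharpless SeO2 allylic oxidation (ene reaction then [2,3]-shift) is selective for the E-methyl of the more electron-rich distal olefin.

**Step 7**
Reactants: **8**
Product: **9**, (2E,6E)-3,7-dimethyl-8-oxoocta-2,6-dien-1-yl acetate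
Conditions: activated MnO2, CH2Cl2, rt
Reagents that add atoms: none
Why: MnO2 oxidises only the allylic alcohol, leaving the acetate and olefin geometry untouched.

**Step 8**
Reactants: **9**
Product: **10**, (2E,6E)-3,7-dimethylnona-2,6,8-trien-1-yl acetate
Conditions: Ph3PCH3Br, n-BuLi, THF, −78 to 0 °C
Reagents that add atoms: methyltriphenylphosphonium bromide, [Br-].C[P+](c1ccccc1)(c1ccccc1)c1ccccc1
Why: Wittig methylenation of the enal with a slight excess of ylide at low temperature gives the terminal 1,3-diene and tolerates the acetate.

**Step 9**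
Reactants: **10**
Product: **11**, (2E,6E)-3,7-dimethylnona-2,6,8-trien-1-ol
Conditions: K2CO3 (cat.), MeOH, 0 °C to rt
Reagents that add atoms: none
Why: Methanolysis (transesterification) removes the acetate so that no allylic acetate, which could ionise to a π-allyl-Pd species, is present in the coupling.

**Step 10**
Reactants: **11** (1.4 equiv) and **6**
Product: **12**, preluffariellolide A, (1S,2S)-2-[(3E,7E,11E)-13-hydroxy-3,7,11-trimethyltrideca-3,7,11-trien-1-yl]-1,3,3-trimethylcyclohexan-1-ol
Conditions: **11**, 9-BBN (3 equiv), THF, 0 °C to rt; then **6**, Pd(dppf)Cl2 (10 mol%), AsPh3, Cs2CO3, DMF/THF/H2O, rt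
Reagents that add atoms: none (9-BBN, [H]B1C2CCCC1CCC2, contributes only hydrogen)
Why: 9-BBN hydroborates only the terminal vinyl group of the diene to give the homoallylic borane (one equivalent is consumed by the O–H), and B-alkyl Suzuki–Miyaura coupling proceeds with retention of the vinyl iodide geometry; no stereocentre is formed or disturbed.

## Compound list

1 | (5E)-6,10-dimethylundeca-5,9-dien-2-one | CC(=O)CC/C=C(\C)CCC=C(C)C | starting material
2 | (4aS,8aS)-2,5,5,8a-tetramethyl-4a,5,6,7,8,8a-hexahydro-4H-chromene | CC1=CC[C@H]2C(C)(C)CCC[C@]2(C)O1 | intermediate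
3 | 4-[(1S,2S)-2-hydroxy-2,6,6-trimethylcyclohexyl]butan-2-one | CC(=O)CC[C@H]1C(C)(C)CCC[C@]1(C)O | intermediate
4 | 4-[(1S,2S)-2,6,6-trimethyl-2-(trimethylsilyloxy)cyclohexyl]butan-2-one | CC(=O)CC[C@H]1C(C)(C)CCC[C@]1(C)O[Si](C)(C)C | intermediate
5 | {[(1S,2S)-2-(but-3-yn-1-yl)-1,3,3-trimethylcyclohexyl]oxy}trimethylsilane | C#CCC[C@H]1C(C)(C)CCC[C@]1(C)O[Si](C)(C)C | intermediate
6 | (1S,2S)-2-[(3E)-4-iodo-3-methylbut-3-en-1-yl]-1,3,3-trimethylcyclohexan-1-ol | I/C=C(\C)CC[C@H]1C(C)(C)CCC[C@]1(C)O | intermediate
7 | (2E)-3,7-dimethylocta-2,6-dien-1-yl acetate | CC(=O)OC/C=C(\C)CCC=C(C)C | starting material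
8 | (2E,6E)-8-hydroxy-3,7-dimethylocta-2,6-dien-1-yl acetate | CC(=O)OC/C=C(\C)CC/C=C(\C)CO | intermediate
9 | (2E,6E)-3,7-dimethyl-8-oxoocta-2,6-dien-1-yl acetate | CC(=O)OC/C=C(\C)CC/C=C(\C)C=O | intermediate
10 | (2E,6E)-3,7-dimethylnona-2,6,8-trien-1-yl acetate | CC(=O)OC/C=C(\C)CC/C=C(\C)C=C | intermediate
11 | (2E,6E)-3,7-dimethylnona-2,6,8-trien-1-ol | OC/C=C(\C)CC/C=C(\C)C=C | intermediate
12 | preluffariellolide A | C/C(=C\CO)CC/C=C(\C)CC/C=C(\C)CC[C@H]1C(C)(C)CCC[C@]1(C)O | target

## Summary

Total steps: 10. Longest linear sequence: 6 (steps 1–5, then 10); the chain branch is steps 6–9, then 10.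

Steps most likely to fail, each with one fallback:

1. **Step 1** (enzymatic cyclisation: conversion and throughput depend on the SHC variant). Fallback: give up asymmetric catalysis; cyclise **1** racemically with ClSO3H in 2-nitropropane at −78 °C, hydrolyse, and resolve hydroxy ketone **3** by preparative chiral SFC.
2. **Step 4** (enolate regiochemistry, allene or internal alkyne by-products, silyl ether loss). Fallback: go through the aldehyde oxidation level instead: haloform cleavage of **3** (NaOBr) to the trans-δ-lactone, DIBAL-H to the lactol, then Ohira–Bestmann homologation to the free alkynol, which enters step 5 with extra Me3Al.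
3. **Step 10** (diene hydroboration regioselectivity and B-alkyl coupling with two free OH groups). Fallback: switch to an allylic sulfone union: trap the alkenylalane of step 5 with paraformaldehyde to give the C9 allylic alcohol, convert it to the bromide, alkylate the C8 phenyl sulfone made from **8**, then remove the sulfone with Pd/LiEt3BH and cleave the acetate.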